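**Retrosynthetic overview**

1. Numbering (eremophilane): ring A = C1–C5/C10, ring B = C5–C10, C14 on C5, C15 on C4, isopropenyl on C7; "cis/trans to C14" names the two faces of the decalin.
2. Feature: ring B, with the angular methyl C14 on C5 and adjacent oxygens on C8 and C9, is the ring of creosol's masked o-benzoquinone (C8 = carbonyl, C9 = ketal carbon). The cis fusion C5/C10 and the cis methyls on C4/C5 are what a boat Cope shift of an endo Z-propenyl group delivers.
3. Target ⇒ ring B adjusted last (C9 ketal → ketone → axial alcohol → senecioate; C8 alcohol → tiglate; C7 isopropenyl from an acetyl group placed on the C6=C7–C8=O enone) ⇒ cis-decalin dienone 8.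
4. 8 ⇒ Cope precursor 7 (C4–C5 formed, C2–C7 broken) ⇒ masked o-benzoquinone 5 + (Z)-2-siloxypenta-1,3-diene 3 (Diels–Alder through the enol double bond; adduct resolved).
5. Ring order: ring B comes from the arene, the bicyclo[2.2.2]octenone bridge is added by cycloaddition, and ring A closes in the Cope step as the bicycle opens.

Key step: step 5

Assumption: the C2 carbinol carried from 11 to 21 is a temporary centre, drawn with the hydroxyl trans to C14; its epimer would converge on the same ketone in step 18.

**Route**

Step 1
Reactants: 1 pent-3-yn-2-one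
Product: 2 (Z)-pent-3-en-2-one
Conditions: H2 (1 atm), Pd/CaCO3 poisoned with Pb(OAc)2, quinoline, pentane, 0 °C
Reagents that add atoms: none
Why: Lindlar-type semi-hydrogenation adds H2 cis to the ynone and should stop at the Z-enone, which is used cold and at once because it drifts to the E isomer with acid, base or light.

Step 2
Reactants: 2 (Z)-pent-3-en-2-one
Product: 3 (Z)-2-(tert-butyldimethylsilyloxy)penta-1,3-diene
Conditions: LDA, THF, −78 °C; then TBSOTf, −78 → 0 °C
Reagents that add atoms: tert-butyldimethylsilyl trifluoromethanesulfonate CC(C)(C)[Si](C)(C)OS(=O)(=O)C(F)(F)F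
Why: Kinetic deprotonation of the acetyl methyl group and O-silylation of the cross-conjugated enolate (silyl enol ether formation) should give the 2-siloxydiene without touching the Z double bond.

Step 3
Reactants: 4 creosol (2-methoxy-4-methylphenol); 3 (Z)-2-(tert-butyldimethylsilyloxy)penta-1,3-diene
Product: 6 racemic bicyclo[2.2.2]octenone adduct (propenyl endo), via masked o-benzoquinone 5 (not isolated)
Conditions: PhI(OAc)2, MeOH, 0 °C, 10 min; then NaHCO3, 3 (4 equiv), MeOH/CH2Cl2, 0 °C → rt
Reagents that add atoms: methanol CO
Why: Oxidative dearomatisation of the phenol with trivalent iodine in methanol gives the masked o-benzoquinone, an electron-poor diene that should add the siloxy-enol double bond of 3 in an inverse-demand Diels–Alder reaction; the CH2 terminus should bond to the δ-carbon of the dienone (C10) and the siloxy-bearing carbon to the α-carbon (C7), with the propenyl group endo (syn to the new C5=C6 bridge) and the bulky siloxy group exo beside the flat C8 carbonyl, while the Z-diene cannot reach the s-cis form and so cannot act as the 4π partner.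

Step 4
Reactants: 6 racemic bicyclo[2.2.2]octenone adduct
Product: 7 single enantiomer of the adduct (absolute configuration as drawn)
Conditions: preparative SFC on an amylose tris(3,5-dimethylphenylcarbamate) phase, CO2/i-PrOH
Reagents that add atoms: none
Why: The adduct is a neutral racemate with no salt-forming handle, so resolution by chromatography on a chiral stationary phase should separate the enantiomers; the one drawn fixes C10 and, through step 5, C4 and C5.

Step 5
Reactants: 7 single enantiomer of the adduct
Product: 8 cis-fused 2-(tert-butyldimethylsilyloxy)-9,9-dimethoxy-4,5-dimethyldecalin-2,6-dien-8-one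
Conditions: degassed mesitylene, 2,6-lutidine (0.1 equiv), BHT (trace), base-washed sealed tube, 170 °C
Reagents that add atoms: none
Why: This is a thermal [3,3]-sigmatropic (siloxy-Cope) shift of the 1,5-diene C4=C3–C2–C7–C6=C5, in which C2–C7 breaks as C4–C5 forms through the boat transition state that the bicyclo[2.2.2]octene imposes on an endo alkenyl group; the closest known reaction type is the Cope rearrangement of endo-vinyl bicyclo[2.2.2]octenones, made from masked o-benzoquinones and dienes, to cis-decalins. Ring A (C1–C5, C10) closes by this sigmatropic C4–C5 bond formation, a six-membered ring forming as the bicycle opens, suprafacially on both allyl units. C5 becomes a stereocentre because C4 can only reach the face of the C5=C6 bridge that looks at the C1–C2 bridge, so ring A is fused on the side of C1 and C14 ends cis to H10 (cis fusion, relayed from the configured C10). C4 is set by the alkene geometry: in the boat the Z-methyl C15 takes the inside position, eclipsed with the C5–C10 bond, and so ends cis to C14, whereas an E-propenyl group would give the trans isomer. The step needs the propenyl group endo and still Z, which the adduct of step 3 and acid-free conditions secure, and it needs the shift to outrun cycloreversion; release of bicyclic strain, the new C6=C7–C8=O enone and the silyl enol ether drive it, and the oxygen on C2 and the carbonyl next to C7 weaken the breaking bond.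

Step 6
Reactants: 8 cis-decalin dienone silyl enol ether
Product: 9 9,9-dimethoxy-4,5-dimethyl-cis-decal-6-ene-2,8-dione
Conditions: 0.5 M HCl, THF, 0 °C → rt
Reagents that add atoms: none
Why: Mild acid hydrolysis of the silyl enol ether (protonation at C3) should free the C2 ketone, while the C9 ketal survives because the adjacent carbonyl destabilises the oxocarbenium ion its hydrolysis needs.

Step 7
Reactants: 9 enedione
Product: 10 7-iodo-9,9-dimethoxy-4,5-dimethyl-cis-decal-6-ene-2,8-dione
Conditions: I2, pyridine/CH2Cl2, rt
Reagents that add atoms: iodine II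
Why: α-Iodination of the enone by the pyridine addition–iodination–elimination sequence (Baylis–Hillman-type α-halogenation) should be selective for C7, since the saturated C2 ketone is not enolised under these conditions.

Step 8
Reactants: 10 iodoenone
Product: 11 7-iodo-9,9-dimethoxy-4,5-dimethyl-cis-decal-6-ene-2,8-diol (both hydroxyls trans to C14)
Conditions: NaBH4, CeCl3·7H2O, MeOH, −78 → 0 °C
Reagents that add atoms: none
Why: Luche 1,2-reduction should deliver hydride to C8 from the outer face of ring B (the face of C14 and H10, anti to the axial methoxy group on C9), the inner face being covered by ring A, so the 8-hydroxyl ends trans to C14; the C2 ketone is reduced in the same operation.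

Step 9
Reactants: 11 iodo diol
Product: 12 2-O-tert-butyldiphenylsilyl ether of 11
Conditions: TBDPSCl, imidazole, DMF, 0 °C → rt
Reagents that add atoms: tert-butyldiphenylsilyl chloride CC(C)(C)[Si](Cl)(c1ccccc1)c1ccccc1
Why: Silyl ether formation should be selective for the unhindered C2 hydroxyl, because the C8 hydroxyl is flanked by the ketal carbon C9 and the iodoalkene carbon C7.

Step 10
Reactants: 12 silyl-protected iodo allylic alcohol
Product: 14 7-acetyl-6-en-8-ol, via ethoxyvinyl diene 13 (not isolated)
Conditions: tributyl(1-ethoxyvinyl)stannane, Pd(PPh3)4 (5 mol %), CuI (10 mol %), DMF, 60 °C; then 0.5 M HCl, THF, 0 °C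
Reagents that add atoms: tributyl(1-ethoxyvinyl)stannane CCOC(=C)[Sn](CCCC)(CCCC)CCCC; water O
Why: Stille coupling of the vinyl iodide with the masked acetyl stannane under zerovalent palladium, then hydrolysis of the very acid-labile ethoxyvinyl ether at 0 °C, should give the methyl ketone while the less labile C9 ketal and the silyl ether survive.

Step 11
Reactants: 14 7-acetyl-6-en-8-ol
Product: 15 7-acetyl-8-ol (acetyl cis to C14, trans to the 8-hydroxyl)
Conditions: H2 (1 atm), [Ir(cod)(PCy3)(py)]PF6 (10 mol %), CH2Cl2, rt
Reagents that add atoms: none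
Why: In this hydroxyl-directed homogeneous hydrogenation the cationic iridium catalyst binds the C8 hydroxyl and delivers H2 to the same face of C6=C7, so H7 ends cis to the hydroxyl and the acetyl group trans to it (cis to C14), which is also the more stable trans-diequatorial arrangement of this enolisable centre.

Step 12
Reactants: 15 7-acetyl-8-ol
Product: 16 7-isopropenyl-8-ol (9,9-dimethoxy, 2-OTBDPS)
Conditions: Zn, CH2Br2, TiCl4 (reagent pre-formed in THF), CH2Cl2, 0 °C → rt
Reagents that add atoms: dibromomethane BrCBr
Why: Lombardo methylenation is non-basic, so it should convert the methyl ketone into the isopropenyl group beside the free β-hydroxyl without retro-aldol cleavage or epimerisation at C7.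

Step 13
Reactants: 16 7-isopropenyl-8-ol
Product: 17 8-tiglate of 16
Conditions: (E)-2-methylbut-2-enoyl chloride, pyridine, DMAP, CH2Cl2, 40 °C
Reagents that add atoms: (E)-2-methylbut-2-enoyl chloride C/C=C(\C)C(=O)Cl
Why: DMAP-catalysed esterification of the one remaining alcohol with tigloyl chloride, with pyridine as the base to avoid ketene formation, should give the tiglate with its E geometry unchanged.

Step 14
Reactants: 17 8-tiglate ketal
Product: 18 9-ketone (8-tiglate, 7-isopropenyl, 2-OTBDPS)
Conditions: p-TsOH·H2O (0.2 equiv), acetone/H2O (10:1), 40 °C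
Reagents that add atoms: water O
Why: Acid-catalysed ketal hydrolysis should unmask the C9 ketone; the acid is kept weak because the isopropenyl group is acid-sensitive and the ketone formed is flanked by the epimerisable centres C8 and C10.

Step 15
Reactants: 18 9-ketone
Product: 19 9-ol (hydroxyl trans to C14, cis to the 8-tiglate)
Conditions: LiAlH(OtBu)3, THF, −78 → −30 °C
Reagents that add atoms: none
Why: Hydride reduction of the α-acyloxy ketone with this bulky, ester-tolerant reagent should occur from the outer face of ring B (cis to H10 and C14, anti to the C8 acyloxy group in the Felkin–Anh sense), because the inner face is blocked by the axial C4–C5 bond of ring A in the chair that keeps the isopropenyl and tiglate groups equatorial; the new axial hydroxyl is therefore cis to the tiglate.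

Step 16
Reactants: 19 9-ol
Product: 20 8-tiglate 9-senecioate (2-OTBDPS)
Conditions: 3-methylbut-2-enoyl chloride, pyridine, DMAP, CH2Cl2, 0 °C → rt
Reagents that add atoms: 3-methylbut-2-enoyl chloride CC(C)=CC(=O)Cl
Why: DMAP-catalysed esterification of the hindered axial alcohol, again with pyridine instead of a trialkylamine to suppress the vinylketene path to the deconjugated ester, should give the senecioate.

Step 17
Reactants: 20 bis-ester silyl ether
Product: 21 2-alcohol (8-tiglate, 9-senecioate)
Conditions: TBAF, AcOH, THF, rt → 40 °C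
Reagents that add atoms: none
Why: Fluoride cleavage of the silyl ether, buffered with acetic acid so that the two unsaturated esters are neither attacked nor shifted, should free the C2 alcohol.

Step 18
Reactants: 21 2-alcohol
Product: 22 CNP0181050.1
Conditions: Dess–Martin periodinane, CH2Cl2, rt
Reagents that add atoms: none
Why: Dess–Martin oxidation of the secondary alcohol is neutral and should give the C2 ketone without touching the esters or the isopropenyl group; no stereocentre is α to C2.

**Compound list**

1 | pent-3-yn-2-one | CC#CC(C)=O | starting material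
2 | (Z)-pent-3-en-2-one | C/C=C\C(C)=O | intermediate
3 | (Z)-2-(tert-butyldimethylsilyloxy)penta-1,3-diene | C=C(O[Si](C)(C)C(C)(C)C)/C=C\C | intermediate
4 | creosol (2-methoxy-4-methylphenol) | Cc1ccc(O)c(OC)c1 | starting material
5 | 6,6-dimethoxy-4-methylcyclohexa-2,4-dien-1-one (masked o-benzoquinone) | O=C1C=CC(C)=CC1(OC)OC | intermediate
6 | racemic 7-(tert-butyldimethylsilyloxy)-3,3-dimethoxy-5-methyl-7-[(Z)-prop-1-enyl]bicyclo[2.2.2]oct-5-en-2-one, propenyl syn to the C5=C6 bridge (racemate; relative configuration drawn) | O=C1[C@H]2C=C(C)[C@@H](C1(OC)OC)C[C@]2(O[Si](C)(C)C(C)(C)C)/C=C\C | intermediate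
7 | the same adduct as the single enantiomer drawn | O=C1[C@H]2C=C(C)[C@@H](C1(OC)OC)C[C@]2(O[Si](C)(C)C(C)(C)C)/C=C\C | intermediate
8 | cis-fused 2-(tert-butyldimethylsilyloxy)-9,9-dimethoxy-4,5-dimethyldecalin-2,6-dien-8-one (C14, C15 and H10 mutually cis) | O=C1C=C[C@@]2(C)[C@H](CC(O[Si](C)(C)C(C)(C)C)=C[C@@H]2C)C1(OC)OC | intermediate
9 | 9,9-dimethoxy-4,5-dimethyl-cis-decal-6-ene-2,8-dione | O=C1C=C[C@@]2(C)[C@H](CC(=O)C[C@@H]2C)C1(OC)OC | intermediate
10 | 7-iodo-9,9-dimethoxy-4,5-dimethyl-cis-decal-6-ene-2,8-dione | O=C1C(I)=C[C@@]2(C)[C@H](CC(=O)C[C@@H]2C)C1(OC)OC | intermediate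
11 | 7-iodo-9,9-dimethoxy-4,5-dimethyl-cis-decal-6-ene-2,8-diol, both hydroxyls trans to C14 | IC1=C[C@@]2(C)[C@H](C[C@@H](O)C[C@@H]2C)C(OC)(OC)[C@@H]1O | intermediate
12 | 2-O-tert-butyldiphenylsilyl ether of 11 | IC1=C[C@@]2(C)[C@H](C[C@@H](O[Si](c3ccccc3)(c3ccccc3)C(C)(C)C)C[C@@H]2C)C(OC)(OC)[C@@H]1O | intermediate
13 | 7-(1-ethoxyvinyl) analogue of 12 | CCOC(=C)C1=C[C@@]2(C)[C@H](C[C@@H](O[Si](c3ccccc3)(c3ccccc3)C(C)(C)C)C[C@@H]2C)C(OC)(OC)[C@@H]1O | intermediate
14 | 7-acetyl-9,9-dimethoxy-4,5-dimethyl-2-(tert-butyldiphenylsilyloxy)-cis-decal-6-en-8-ol | CC(=O)C1=C[C@@]2(C)[C@H](C[C@@H](O[Si](c3ccccc3)(c3ccccc3)C(C)(C)C)C[C@@H]2C)C(OC)(OC)[C@@H]1O | intermediate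
15 | 7-acetyl-9,9-dimethoxy-4,5-dimethyl-2-(tert-butyldiphenylsilyloxy)-cis-decalin-8-ol, acetyl cis to C14 and trans to the 8-hydroxyl | CC(=O)[C@H]1C[C@@]2(C)[C@H](C[C@@H](O[Si](c3ccccc3)(c3ccccc3)C(C)(C)C)C[C@@H]2C)C(OC)(OC)[C@@H]1O | intermediate
16 | 7-isopropenyl analogue of 15 (9,9-dimethoxy-2-silyloxy-cis-eremophil-11-en-8-ol) | C=C(C)[C@H]1C[C@@]2(C)[C@H](C[C@@H](O[Si](c3ccccc3)(c3ccccc3)C(C)(C)C)C[C@@H]2C)C(OC)(OC)[C@@H]1O | intermediate
17 | 8-tiglate of 16 | C=C(C)[C@H]1C[C@@]2(C)[C@H](C[C@@H](O[Si](c3ccccc3)(c3ccccc3)C(C)(C)C)C[C@@H]2C)C(OC)(OC)[C@@H]1OC(=O)/C(C)=C/C | intermediate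
18 | 9-ketone: 8-tigloyloxy-2-silyloxy-cis-eremophil-11-en-9-one | C=C(C)[C@H]1C[C@@]2(C)[C@H](C[C@@H](O[Si](c3ccccc3)(c3ccccc3)C(C)(C)C)C[C@@H]2C)C(=O)[C@@H]1OC(=O)/C(C)=C/C | intermediate
19 | 9-ol: 8-tigloyloxy-2-silyloxy-cis-eremophil-11-en-9-ol, 9-hydroxyl cis to the tiglate and trans to C14 | C=C(C)[C@H]1C[C@@]2(C)[C@H](C[C@@H](O[Si](c3ccccc3)(c3ccccc3)C(C)(C)C)C[C@@H]2C)[C@H](O)[C@@H]1OC(=O)/C(C)=C/C | intermediate
20 | 9-senecioate of 19 | C=C(C)[C@H]1C[C@@]2(C)[C@H](C[C@@H](O[Si](c3ccccc3)(c3ccccc3)C(C)(C)C)C[C@@H]2C)[C@H](OC(=O)C=C(C)C)[C@@H]1OC(=O)/C(C)=C/C | intermediate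
21 | 2-alcohol: 9-senecioyloxy-8-tigloyloxy-cis-eremophil-11-en-2-ol | C=C(C)[C@H]1C[C@@]2(C)[C@H](C[C@@H](O)C[C@@H]2C)[C@H](OC(=O)C=C(C)C)[C@@H]1OC(=O)/C(C)=C/C | intermediate
22 | CNP0181050.1 (9-senecioyloxy-8-tigloyloxy-cis-eremophil-11-en-2-one) | C=C(C)[C@H]1C[C@@]2(C)[C@H](CC(=O)C[C@@H]2C)[C@H](OC(=O)C=C(C)C)[C@@H]1OC(=O)/C(C)=C/C | target

**Step count**

Total: 18 steps. Longest linear sequence: 18 steps (1 → 22); creosol 4 enters at step 3.

**Steps most likely to fail**

Step 5 (Cope shift). The Z-methyl must sit inside the boat, which raises the barrier. At the temperature then required, cycloreversion of 7 to 5 and 3 (with loss of 5 by dimerisation) and thermal drift of the alkene geometry could outrun the [3,3] shift. Fallback, setting out from 7: the silyl group is removed with HF·pyridine in THF to give the tertiary allylic alcohol F1. Treatment with KH and 18-crown-6 in THF at 0 °C should bring about the alkoxide-accelerated (anionic oxy-Cope) rearrangement through the same bicycle-enforced boat. Quenching the resulting C2 enolate with aqueous NH4Cl should give the dione directly, so the route is rejoined at 9 and steps 5 and 6 are replaced. The alkoxide could also cleave and re-close by Michael addition, which leads to the same skeleton but makes C4 less secure.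

Step 3 (oxidation and cycloaddition). The silyl enol ether may be consumed by methanolysis in the oxidation medium, self-dimerisation of 5 may outrun the cross-cycloaddition, and the twisted Z-propenyl group may compete poorly with the siloxy group for the endo position. Fallback, setting out from 1 and 4: 1 is silylated (TBSOTf, Et3N, CH2Cl2, 0 °C) to the planar enyne 2-(tert-butyldimethylsilyloxy)pent-1-en-3-yne F2. This is added to 5, generated from 4 as before, to give the propynyl adduct F3, in which the rod-like alkynyl group should take the endo position. Semi-hydrogenation (H2, Pd/CaCO3 poisoned with Pb(OAc)2, quinoline) then creates the Z-propenyl group after the cycloaddition, and the route is rejoined at 6.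

Step 14 (ketal hydrolysis). Ionisation of the ketal is slowed by the neighbouring acyloxy group. Under forcing acid the tiglate could participate (acyl transfer or loss), the isopropenyl double bond could hydrate or migrate, or the new ketone could epimerise at C10. Fallback, setting out from 16: the ketal is hydrolysed at the hydroxy stage, where milder acid should suffice (p-TsOH·H2O, acetone/H2O), to give the α-hydroxy ketone F4. Reduction with NaBH4 in MeOH at −40 °C, from the outer face, should give the cis-8,9-diol F5. Selective acylation of the equatorial 8-hydroxyl with one equivalent of tigloyl chloride (pyridine, −20 °C) rejoins the route at 19.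

Further compounds
F1 | step 5 | 7-hydroxy-3,3-dimethoxy-5-methyl-7-[(Z)-prop-1-enyl]bicyclo[2.2.2]oct-5-en-2-one (desilylated 7) | O=C1[C@H]2C=C(C)[C@@H](C1(OC)OC)C[C@]2(O)/C=C\C
F2 | step 3 | 2-(tert-butyldimethylsilyloxy)pent-1-en-3-yne | C=C(O[Si](C)(C)C(C)(C)C)C#CC
F3 | step 3 | racemic 7-(tert-butyldimethylsilyloxy)-3,3-dimethoxy-5-methyl-7-(prop-1-ynyl)bicyclo[2.2.2]oct-5-en-2-one, propynyl syn to the C5=C6 bridge (relative configuration drawn) | O=C1[C@H]2C=C(C)[C@@H](C1(OC)OC)C[C@]2(O[Si](C)(C)C(C)(C)C)C#CC
F4 | step 14 | 8-hydroxy-2-(tert-butyldiphenylsilyloxy)-cis-eremophil-11-en-9-one | C=C(C)[C@H]1C[C@@]2(C)[C@H](C[C@@H](O[Si](c3ccccc3)(c3ccccc3)C(C)(C)C)C[C@@H]2C)C(=O)[C@@H]1O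
F5 | step 14 | 2-(tert-butyldiphenylsilyloxy)-cis-eremophil-11-ene-8,9-diol (both hydroxyls trans to C14) | C=C(C)[C@H]1C[C@@]2(C)[C@H](C[C@@H](O[Si](c3ccccc3)(c3ccccc3)C(C)(C)C)C[C@@H]2C)[C@H](O)[C@@H]1O
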